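**Plan**
- Retrosynthetic cuts: C8–aryl (Grignard addition), then C7–CH3 and C7=C8 (conjugate methylation of a nitroalkene made by Henry condensation), then the ring bonds C1–C6 and C4–C5 ([4+2]), last the C5=C6 double bond of the dienophile (α-methylenation).
- Enabling feature: in the ring (C1 ketone, C2=C3 alkene, C4 methoxy carbon, C5 CH2, C6 quaternary) C1 and C4 both carry oxygen on either side of the C2=C3 double bond, as C2 and C5 of a 2-alkoxyfuran do. C5 and C6 are the two carbons of a 1,1-disubstituted alkene that bears allyl and the C7 carbon.
- Forward: pent-4-enal gives 2-allylacrolein; its cycloaddition with 2-methoxyfuran closes the only carbocycle. The oxygen bridge is opened in the same flask by O-methylation, so the C4 methyl ether and the C1 ketone appear together.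
- The side chain then grows from the formyl carbon (C7): nitroalkene, methyl at C7 with in-situ Nef reaction to the C8 aldehyde, aryl at C8.
- Stereochemistry: C6 from the chiral Lewis acid (face of the dienophile), C4 from exo placement of the formyl group (cis to the oxygen bridge), C7 from the chiral copper catalyst, C8 from Felkin–Anh addition anti to the quaternary C6.

Key step: step 2

Assumption: megaphone numbering (C1 ketone to C8 carbinol) is used throughout; the catalyst antipodes named in steps 2 and 4 are those expected from the accepted stereochemical models, and if either sense of induction proves opposite the mirror-image catalyst is used without other change.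

Step 1
Reactants: 1 pent-4-enal; 2 formaldehyde (37% aqueous)
Product: 3 2-methylidenepent-4-enal (2-allylacrolein)
Conditions: pyrrolidine (10 mol%), propionic acid (10 mol%), i-PrOH, 45 °C
Reagents that add atoms: none
Why: Amine-catalysed Mannich condensation with formaldehyde followed by β-elimination of the amine (α-methylenation of an aldehyde) is general for α-unbranched aldehydes, and no stereocentre is formed.

Step 2
Reactants: 3 2-methylidenepent-4-enal (1.2 equiv); 4 2-methoxyfuran
Product: 7 (1R,5R)-5-methoxy-2-oxo-1-(prop-2-en-1-yl)cyclohex-3-ene-1-carbaldehyde, via bridged ketal 5 (not isolated), via oxocarbenium salt 6 (not isolated)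
Conditions: oxazaborolidinium triflimide from (S)-α,α-diphenylprolinol and o-tolylboroxine (20 mol%), CH2Cl2, −78 °C, 4 added slowly; then Me3OBF4 (1.5 equiv), −78 → 0 °C; then cold aq. NaHCO3
Reagents that add atoms: trimethyloxonium tetrafluoroborate, C[O+](C)C.F[B-](F)(F)F; water, O
Why: Proposed new method: the catalyst binds the formyl group of 3 in its s-trans form, the unsubstituted α-carbon of the furan attacks the methylene carbon and the developing enolate carbon closes on the methoxy-bearing furan carbon (asynchronous [4+2]; if stepwise, Michael addition followed by 6-exo-trig capture of the 2-methoxyfuranium ion), so that C4–C5, C1–C6 and the six-membered ring form in one event as the 7-oxanorbornene ketal 5. The closest known reaction types are oxazaborolidinium-catalysed exo cycloadditions of 2-substituted acroleins with furan, thermal cycloadditions of 2-alkoxyfurans that end with opening of the bridged ketal, and O-alkylation of ketals by trialkyloxonium salts to oxocarbenium ions; their combination on this substrate pair is untested. C6 is set by the catalyst, which should leave only the Si face of the α-carbon (CHO > allyl > CH2) open to the furan, and C4 follows from exo placement of the formyl group, cis to the oxygen bridge with allyl endo, the normal preference of 2-substituted acroleins. The regiochemistry needed (furan C5 to the CH2, furan C2 to the quaternary carbon) is secured by the methoxy group, which makes C5 the nucleophilic terminus, and the competing conjugate alkylation with re-aromatisation is held back by low temperature and the absence of a proton shuttle. The trimethyloxonium ion then methylates the bridging oxygen, the only site whose alkylation is productive because loss of the exocyclic methoxy group would need a bridgehead oxocarbenium ion, and the strained C1–O bond breaks to give cation 6 with the C4 oxygen already methylated. Water converts 6 into the C1 ketone with loss of methanol, and because the C4 oxygen is never free the bridged lactol (and loss of the formyl group) expected for a cis-4-hydroxy-6-formyl enone is avoided.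

Step 3
Reactants: 7 (1R,5R)-5-methoxy-2-oxo-1-(prop-2-en-1-yl)cyclohex-3-ene-1-carbaldehyde; 8 nitromethane
Product: 11 (4R,6R)-4-methoxy-6-[(E)-2-nitroethenyl]-6-(prop-2-en-1-yl)cyclohex-2-en-1-one, via nitroaldol 9 (not isolated), via nitroaldol mesylate 10 (not isolated)
Conditions: MeNO2 (solvent), Et3N (0.3 equiv), 0 °C → rt; then CH2Cl2, MsCl (1.5 equiv), Et3N (3 equiv), −20 → 0 °C
Reagents that add atoms: none
Why: Henry addition to the non-enolisable, activated aldehyde followed by mesylation and E1cB elimination should give the E-nitroalkene, the amine base being too weakly nucleophilic to cleave the β-keto aldehyde and C6 having no hydrogen that would allow deconjugation; no stereocentre is created.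

Step 4
Reactants: 11 (4R,6R)-4-methoxy-6-[(E)-2-nitroethenyl]-6-(prop-2-en-1-yl)cyclohex-2-en-1-one
Product: 13 (2S)-2-[(1R,5R)-5-methoxy-2-oxo-1-(prop-2-en-1-yl)cyclohex-3-en-1-yl]propanal, via methylzinc nitronate 12 (not isolated)
Conditions: Cu(OTf)2 (5 mol%), (S,R,R)-binaphthol bis(1-phenylethyl)amine phosphoramidite (10 mol%), Me2Zn (2.5 equiv), toluene, −30 °C; then cannulated into 15% aq. H2SO4/THF, 0 °C
Reagents that add atoms: dimethylzinc, C[Zn]C; water, O
Why: Copper-catalysed asymmetric conjugate addition of dimethylzinc should select the nitroalkene, a far stronger acceptor than the hindered ring enone, and set C7 by catalyst-controlled delivery of methyl to its Si face, and quenching the zinc nitronate directly into strong acid (Nef reaction) should give the aldehyde without a free basic nitronate that could add to the enone.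

Step 5
Reactants: 13 (2S)-2-[(1R,5R)-5-methoxy-2-oxo-1-(prop-2-en-1-yl)cyclohex-3-en-1-yl]propanal; 14 5-bromo-1,2,3-trimethoxybenzene
Product: 16 megaphone, (4R,6R)-6-[(1R,2S)-1-hydroxy-1-(3,4,5-trimethoxyphenyl)propan-2-yl]-4-methoxy-6-(prop-2-en-1-yl)cyclohex-2-en-1-one, via aryl Grignard reagent 15 (not isolated)
Conditions: 14, Mg, cat. I2, THF, reflux; then 13, THF, −78 °C, 15 (1.1 equiv) added dropwise; aq. NH4Cl
Reagents that add atoms: none
Why: Grignard addition should be faster at the aldehyde than at the hindered, conjugated C1 ketone, and Felkin–Anh attack anti to the quaternary C6 substituent should give the 7,8-syn carbinol, that is C8 R.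

**Compound list**
1 | pent-4-enal | C=CCCC=O | starting material
2 | formaldehyde | C=O | starting material
3 | 2-methylidenepent-4-enal (2-allylacrolein) | C=CCC(=C)C=O | intermediate
4 | 2-methoxyfuran | COc1ccco1 | starting material
5 | (1R,2R,4R)-1-methoxy-2-(prop-2-en-1-yl)-7-oxabicyclo[2.2.1]hept-5-ene-2-carbaldehyde (exo-formyl bridged ketal) | C=CC[C@]1(C=O)C[C@@H]2C=C[C@@]1(OC)O2 | intermediate
6 | (4R,6R)-6-formyl-1,4-dimethoxy-6-(prop-2-en-1-yl)cyclohex-2-en-1-ylium tetrafluoroborate (O-methyl oxocarbenium ion of 7) | C=CC[C@]1(C=O)C[C@@H](OC)C=CC1=[O+]C.F[B-](F)(F)F | intermediate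
7 | (1R,5R)-5-methoxy-2-oxo-1-(prop-2-en-1-yl)cyclohex-3-ene-1-carbaldehyde | C=CC[C@]1(C=O)C[C@@H](OC)C=CC1=O | intermediate
8 | nitromethane | C[N+](=O)[O-] | starting material
9 | (4R,6R)-6-(1-hydroxy-2-nitroethyl)-4-methoxy-6-(prop-2-en-1-yl)cyclohex-2-en-1-one (both carbinol epimers) | C=CC[C@]1(C(O)C[N+](=O)[O-])C[C@@H](OC)C=CC1=O | intermediate
10 | methanesulfonate of 9 | C=CC[C@]1(C(OS(C)(=O)=O)C[N+](=O)[O-])C[C@@H](OC)C=CC1=O | intermediate
11 | (4R,6R)-4-methoxy-6-[(E)-2-nitroethenyl]-6-(prop-2-en-1-yl)cyclohex-2-en-1-one | C=CC[C@]1(/C=C/[N+](=O)[O-])C[C@@H](OC)C=CC1=O | intermediate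
12 | methylzinc nitronate of the C7-methylated nitroalkane (C7 S) | C=CC[C@]1([C@H](C)C=[N+]([O-])O[Zn]C)C[C@@H](OC)C=CC1=O | intermediate
13 | (2S)-2-[(1R,5R)-5-methoxy-2-oxo-1-(prop-2-en-1-yl)cyclohex-3-en-1-yl]propanal | C=CC[C@]1([C@H](C)C=O)C[C@@H](OC)C=CC1=O | intermediate
14 | 5-bromo-1,2,3-trimethoxybenzene | COc1cc(Br)cc(OC)c1OC | starting material
15 | (3,4,5-trimethoxyphenyl)magnesium bromide | COc1cc([Mg]Br)cc(OC)c1OC | intermediate
16 | megaphone | C=CC[C@]1([C@H](C)[C@@H](O)c2cc(OC)c(OC)c(OC)c2)C[C@@H](OC)C=CC1=O | target

**Totals**
Total step count: 5. Longest linear sequence: 5 steps (1 → 3 → 7 → 11 → 13 → 16); 15 is made from 14 in the flask of step 5.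

**Steps most likely to fail**

1. Step 2 (proposed new method).
   - What may go wrong:
     - the zwitterion formed by the first C–C bond may lose a proton, so that the furan re-aromatises (conjugate alkylation) instead of closing the ring;
     - acid from the catalyst may open the ketal before the oxonium salt has methylated the bridging oxygen, which frees the C4 hydroxyl cis to the formyl group (lactol formation, formyl loss);
     - face discrimination may be weak with a furan far more reactive than the dienes this catalyst type is used with.
   - Fallback (known chemistry: formylation, O-allylation, Claisen rearrangement): the cycloaddition is given up and the ring is taken ready-made. The detour does not branch from an intermediate; it sets out in place of 3 (none of 1–4 is carried on) and comes back to the route at 7. The known (R)-4-methoxycyclohex-2-en-1-one F1 is formylated at C6 (LDA, then 2,2,2-trifluoroethyl formate) to (4R)-6-(hydroxymethylidene)-4-methoxycyclohex-2-en-1-one F2. O-Allylation (allyl bromide, K2CO3, acetone) gives (4R)-4-methoxy-6-[(prop-2-en-1-yloxy)methylidene]cyclohex-2-en-1-one F3. Claisen rearrangement in hot toluene should deliver allyl to C6 on the face away from the C4 methoxy group and so give 7.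

2. Step 4.
   - What may go wrong:
     - methyl transfer to the ring enone;
     - cyclisation of the metal nitronate onto the enone (bicyclo[2.2.2]octanone formation);
     - a mismatch between the facial bias of the catalyst and that of the neighbouring quaternary centre at C7;
     - C-protonation of the nitronate in place of the Nef reaction.
   - Fallback (no copper, no nitronate): it sets out from 7 and returns at 13. Wittig reaction of 7 with the ylide from (methoxymethyl)triphenylphosphonium chloride and KHMDS gives (4R,6R)-4-methoxy-6-(2-methoxyethenyl)-6-(prop-2-en-1-yl)cyclohex-2-en-1-one F4. Simmons–Smith-type cyclopropanation (Et2Zn, CH2I2), in which the electron-rich enol ether should react ahead of the allyl group, gives (4R,6R)-4-methoxy-6-(2-methoxycyclopropyl)-6-(prop-2-en-1-yl)cyclohex-2-en-1-one F5. Aqueous acid opens the donor-substituted ring by protonation at its CH2, which becomes the C7 methyl group, and releases aldehyde 13. C7 is then set by the face of cyclopropanation and can be corrected by equilibration of the epimerisable α-centre of 13 and separation.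

3. Step 5.
   - What may go wrong:
     - competing addition to the ring ketone or enone;
     - erosion of Felkin–Anh control;
     - epimerisation at C7 by the basic reagent.
   - Fallback (reagent control in place of substrate control): it sets out from 13 and returns at 16. The aryl group is transferred from an arylzinc species generated from (3,4,5-trimethoxyphenyl)boronic acid F6 and Et2Zn in the presence of a chiral amino-alcohol ligand (catalytic enantioselective aryl transfer to aldehydes). Such reagents are non-basic and do not add to ketones, and the ligand antipode is chosen to give C8 R.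

**Further compounds**
F1 | step 2 | (R)-4-methoxycyclohex-2-en-1-one | O=C1C=C[C@H](OC)CC1
F2 | step 2 | (4R)-6-(hydroxymethylidene)-4-methoxycyclohex-2-en-1-one | OC=C1C[C@@H](OC)C=CC1=O
F3 | step 2 | (4R)-4-methoxy-6-[(prop-2-en-1-yloxy)methylidene]cyclohex-2-en-1-one | C=CCOC=C1C[C@@H](OC)C=CC1=O
F4 | step 4 | (4R,6R)-4-methoxy-6-(2-methoxyethenyl)-6-(prop-2-en-1-yl)cyclohex-2-en-1-one | C=CC[C@]1(C=COC)C[C@@H](OC)C=CC1=O
F5 | step 4 | (4R,6R)-4-methoxy-6-(2-methoxycyclopropyl)-6-(prop-2-en-1-yl)cyclohex-2-en-1-one | C=CC[C@]1([C@@H]2CC2OC)C[C@@H](OC)C=CC1=O
F6 | step 5 | (3,4,5-trimethoxyphenyl)boronic acid | COc1cc(B(O)O)cc(OC)c1OC
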